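**Strategy**

- Retrosynthetic cuts, in order: the palmitate C–O bond; the C6–H bond (alcohol back to ketone); one C4–CH3 bond; the C3=C3a double bond (back to a 3a-hydroxy lactone); the lactone O1–C7a bond (strategic cut); the quinol C–OH bond (back to a phenol); the aryl–CH2 bond (to 4-bromo-3,5-dimethylphenol and tert-butyl bromoacetate).
- Enabling feature: the carbocycle C3a–C4–C5–C6–C7–C7a hides a mirror plane through C3a and C6. C4 and C7a are both methyl-bearing neighbours of C3a (which carries the C3–C2 lactone arm) and both lie meta to the C6 oxygen. The ring is therefore a 3,5-dimethylphenol with a para CH2CO2H group, and C7a is one of two enantiotopic enone β-carbons of its dearomatised form.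
- Forward order: the six-membered ring is the arene itself, dearomatised to a 2,5-cyclohexadienone. The γ-lactone ring is closed onto it by a catalytic enantioselective oxa-Michael addition of the free acid and then dehydrated to the butenolide. The second C4 methyl, the C6 hydride and the palmitoyl group follow.
- Stereochemistry: C7a comes from catalyst control in the desymmetrisation (C3a is transient and tied to C7a by the cis ring fusion). C6 comes from substrate control in the ketone reduction, with hydride entering opposite the axial 7a- and 4-methyl groups.

Key step: step 6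

Remark on the chemistry: the sense of induction of a cinchona squaramide cannot be predicted for this new substrate; the quinine-derived catalyst is written, and its quinidine-derived pseudoenantiomer would replace it if it proved to give the (7aS) series.

**Route**

Step 1
Reactants: 1 4-bromo-3,5-dimethylphenol
Product: 2 (4-bromo-3,5-dimethylphenoxy)(tert-butyl)dimethylsilane
Conditions: TBSCl, imidazole, DMF, rt
Reagents that add atoms: tert-butyldimethylsilyl chloride (TBSCl), CC(C)(C)[Si](C)(C)Cl
Why: Standard silylation of a phenol (TBSCl–imidazole in DMF) masks the acidic hydroxyl, which would otherwise protonate the zinc enolate of step 2.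

Step 2
Reactants: 2 (4-bromo-3,5-dimethylphenoxy)(tert-butyl)dimethylsilane; 3 tert-butyl bromoacetate
Product: 5 tert-butyl [4-(tert-butyldimethylsilyloxy)-2,6-dimethylphenyl]acetate, via Reformatsky reagent 4 (not isolated)
Conditions: 3, Zn dust (TMSCl-activated), THF, rt; then 2, Pd(dba)2 [bis(dibenzylideneacetone)palladium] (2 mol%), P(t-Bu)3 (2 mol%), THF, rt to 50 °C
Reagents that add atoms: none
Why: Negishi-type Pd-catalysed α-arylation of an ester through its Reformatsky reagent: oxidative addition of the aryl bromide to zerovalent palladium carrying the bulky, electron-rich P(t-Bu)3, transmetallation from zinc and reductive elimination form the aryl–CH2 bond; the method is established for ortho-substituted aryl bromides, and the weakly basic zinc enolate leaves the silyl ether and the tert-butyl ester alone.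

Step 3
Reactants: 5 tert-butyl [4-(tert-butyldimethylsilyloxy)-2,6-dimethylphenyl]acetate
Product: 6 tert-butyl (4-hydroxy-2,6-dimethylphenyl)acetate
Conditions: Bu4NF, AcOH, THF, 0 °C
Reagents that add atoms: none
Why: Fluoride-induced cleavage of an aryl silyl ether (driven by the strong Si–F bond); the acetic acid buffer keeps the phenoxide from side reactions and the tert-butyl ester is inert.

Step 4
Reactants: 6 tert-butyl (4-hydroxy-2,6-dimethylphenyl)acetate
Product: 7 tert-butyl (1-hydroxy-2,6-dimethyl-4-oxocyclohexa-2,5-dien-1-yl)acetate (achiral p-quinol)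
Conditions: PhI(OAc)2, MeCN/H2O (3:1), 0 °C
Reagents that add atoms: water, O
Why: Oxidative dearomatisation of a para-substituted phenol with a trivalent iodine reagent: the phenol oxygen exchanges for acetate on iodine, PhI leaves, and water captures the electron-poor ring at the para carbon to give the p-quinol; the product has a mirror plane through C1 and C4, and the tert-butyl ester keeps the carboxyl group from taking part.

Step 5
Reactants: 7 tert-butyl (1-hydroxy-2,6-dimethyl-4-oxocyclohexa-2,5-dien-1-yl)acetate
Product: 8 (1-hydroxy-2,6-dimethyl-4-oxocyclohexa-2,5-dien-1-yl)acetic acid (achiral; used at once)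
Conditions: TFA/CH2Cl2 (1:4), 0 °C, about 1 h; toluene co-evaporation below 10 °C
Reagents that add atoms: none
Why: Acidolysis of a tert-butyl ester through the tert-butyl cation (lost as isobutene); the tertiary quinol hydroxyl should survive because its ionisation would give a cation cross-conjugated with the carbonyl group, and the cold, brief exposure is meant to keep acid-promoted ring closure of 8 to a minimum.

Step 6
Reactants: 8 (1-hydroxy-2,6-dimethyl-4-oxocyclohexa-2,5-dien-1-yl)acetic acid
Product: 9 (3aR,7aR)-3a-hydroxy-4,7a-dimethyl-3,3a,7,7a-tetrahydro-1-benzofuran-2,6-dione (cis-fused)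
Conditions: quinine-derived squaramide [3-(3,5-bis(trifluoromethyl)anilino)-4-(9-deoxy-epi-quinin-9-ylamino)cyclobut-3-ene-1,2-dione] (10 mol%), CH2Cl2/toluene, −40 °C; cold filtration through silica
Reagents that add atoms: none
Why: Proposed new method: the quinuclidine nitrogen should deprotonate the acid to a tight ammonium carboxylate while the squaramide N–H groups hold the dienone carbonyl, so that the carboxylate oxygen adds in a conjugate sense to one methyl-bearing β-carbon and the resulting dienol is protonated at C7 by the ammonium ion, which releases the catalyst. The closest known reaction type is the organocatalytic desymmetrising intramolecular oxa-Michael addition of 4-hydroxy-2,5-cyclohexadienones that carry a tethered oxygen nucleophile, and the same hydroxy lactone skeleton is known to form spontaneously, as a racemate, from the quinol acetic acid without ring methyl groups; not yet shown are a carboxylic acid as the nucleophile in the asymmetric version and a tetrasubstituted C–O centre at a β-methyl enone carbon. The γ-lactone ring (O1, C2, C3, C3a, C7a) closes 5-exo-trig by the O1–C7a bond. C7a is fixed by the catalyst, which picks one of the two enantiotopic enone arms, and C3a follows from it because the two-atom tether on the quaternary carbon can only reach the cis face. The selectivity required is enantiotopic-group selectivity under kinetic control, since the addition is reversible; the substrate offers no bias between the arms, but its β-methyl groups slow the uncatalysed closure and its symmetry removes every regiochemical alternative, so the chiral ion pair alone should decide.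

Step 7
Reactants: 9 (3aR,7aR)-3a-hydroxy-4,7a-dimethyl-3,3a,7,7a-tetrahydro-1-benzofuran-2,6-dione
Product: 11 (7aR)-4,7a-dimethyl-7,7a-dihydro-1-benzofuran-2,6-dione, via Burgess sulfamate 10 (not isolated)
Conditions: Burgess reagent (Et3N+SO2N−CO2Me), THF, rt then 50 °C; carried out directly after step 6
Reagents that add atoms: none
Why: Burgess dehydration: the tertiary 3a-hydroxyl is sulfamoylated to 10, which loses the sulfamate by intramolecular syn elimination with the acidic C3 hydrogen cis to it on the five-membered ring, the only β-hydrogen available because C4 and C7a carry none, so the butenolide should form regiospecifically under non-basic conditions that do not reopen the lactone; C7a is untouched and the C3a centre disappears.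

Step 8
Reactants: 11 (7aR)-4,7a-dimethyl-7,7a-dihydro-1-benzofuran-2,6-dione
Product: 13 (R)-dehydrololiolide [(7aR)-4,4,7a-trimethyl-5,7a-dihydro-1-benzofuran-2,6(4H,7H)-dione], via silyl enol ether 12 (not isolated)
Conditions: Me2CuLi (from CuI and 2 MeLi), TMSCl, THF/Et2O, −78 °C; then 1 M HCl, THF, 0 °C
Reagents that add atoms: lithium dimethylcuprate, [Li+].C[Cu-]C (made in the flask from methyllithium, [Li]C, and CuI)
Why: Conjugate addition of a Gilman cuprate with TMSCl acceleration, the standard way to a quaternary carbon from a β,β-disubstituted cyclohexenone: the methyl group should go to C4, the β-carbon of the ketone (the stronger acceptor), rather than to C3 (α to the lactone carbonyl, electronically mismatched) or C3a (tetrasubstituted and flanked by quaternary C7a), the enolate is trapped as silyl enol ether 12 so that no free enolate meets the β-acyloxy ketone, and dilute acid returns the ketone; C4 becomes a non-stereogenic gem-dimethyl carbon.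

Step 9
Reactants: 13 (R)-dehydrololiolide
Product: 14 (−)-loliolide [(6S,7aR)-6-hydroxy-4,4,7a-trimethyl-5,6,7,7a-tetrahydro-1-benzofuran-2(4H)-one]
Conditions: LiBH(s-Bu)3, THF, −78 °C; AcOH quench
Reagents that add atoms: none
Why: Ketone reduction with a bulky trialkylborohydride under steric approach control: in the chair that the planar butenolide enforces, the 7a-methyl and one 4-methyl are axial on the same face and both 1,3 to C6, so hydride should enter from the opposite, equatorial side and give the axial (6S) alcohol cis to the 7a-methyl (as in the reduction of 3,3,5-trimethylcyclohexanone), while the fully β-substituted butenolide should not be reduced at −78 °C.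

Step 10
Reactants: 14 (−)-loliolide; 15 palmitoyl chloride (hexadecanoyl chloride)
Product: 16 (−)-3-O-palmitoylloliolide [(6S,7aR)-4,4,7a-trimethyl-2-oxo-2,4,5,6,7,7a-hexahydro-1-benzofuran-6-yl hexadecanoate]
Conditions: pyridine, DMAP (cat.), CH2Cl2, 0 °C to rt
Reagents that add atoms: none
Why: DMAP-catalysed acylation of a secondary alcohol by an acid chloride through the acylpyridinium ion; the C6–O bond is not broken, so the configuration is retained, and the hindered axial hydroxyl of loliolide-type alcohols is known to accept acyl groups.

**Compound list**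

1 | 4-bromo-3,5-dimethylphenol | Cc1cc(O)cc(C)c1Br | starting material
2 | (4-bromo-3,5-dimethylphenoxy)(tert-butyl)dimethylsilane | Cc1cc(O[Si](C)(C)C(C)(C)C)cc(C)c1Br | intermediate
3 | tert-butyl bromoacetate | BrCC(=O)OC(C)(C)C | starting material
4 | bromo(2-tert-butoxy-2-oxoethyl)zinc, Reformatsky reagent (made and used in THF solution) | Br[Zn]CC(=O)OC(C)(C)C | intermediate
5 | tert-butyl [4-(tert-butyldimethylsilyloxy)-2,6-dimethylphenyl]acetate | Cc1cc(O[Si](C)(C)C(C)(C)C)cc(C)c1CC(=O)OC(C)(C)C | intermediate
6 | tert-butyl (4-hydroxy-2,6-dimethylphenyl)acetate | Cc1cc(O)cc(C)c1CC(=O)OC(C)(C)C | intermediate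
7 | tert-butyl (1-hydroxy-2,6-dimethyl-4-oxocyclohexa-2,5-dien-1-yl)acetate | CC1=CC(=O)C=C(C)C1(O)CC(=O)OC(C)(C)C | intermediate
8 | (1-hydroxy-2,6-dimethyl-4-oxocyclohexa-2,5-dien-1-yl)acetic acid | CC1=CC(=O)C=C(C)C1(O)CC(=O)O | intermediate
9 | (3aR,7aR)-3a-hydroxy-4,7a-dimethyl-3,3a,7,7a-tetrahydro-1-benzofuran-2,6-dione | O=C1C[C@@]2(O)C(C)=CC(=O)C[C@@]2(C)O1 | intermediate
10 | triethylammonium salt of the 3a-O-[N-(methoxycarbonyl)sulfamoyl] derivative of 9 (formed in the flask) | O=C1C[C@@]2(OS(=O)(=O)[N-]C(=O)OC)C(C)=CC(=O)C[C@@]2(C)O1.CC[NH+](CC)CC | intermediate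
11 | (7aR)-4,7a-dimethyl-7,7a-dihydro-1-benzofuran-2,6-dione | O=C1C=C2C(C)=CC(=O)C[C@@]2(C)O1 | intermediate
12 | (7aR)-4,4,7a-trimethyl-6-(trimethylsilyloxy)-7,7a-dihydro-1-benzofuran-2(4H)-one, silyl enol ether (formed in the flask) | O=C1C=C2C(C)(C)C=C(O[Si](C)(C)C)C[C@@]2(C)O1 | intermediate
13 | (R)-dehydrololiolide, (7aR)-4,4,7a-trimethyl-5,7a-dihydro-1-benzofuran-2,6(4H,7H)-dione | O=C1C=C2C(C)(C)CC(=O)C[C@@]2(C)O1 | intermediate
14 | (−)-loliolide, (6S,7aR)-6-hydroxy-4,4,7a-trimethyl-5,6,7,7a-tetrahydro-1-benzofuran-2(4H)-one | O[C@H]1CC(C)(C)C2=CC(=O)O[C@]2(C)C1 | intermediate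
15 | palmitoyl chloride | CCCCCCCCCCCCCCCC(=O)Cl | starting material
16 | (−)-3-O-palmitoylloliolide, (6S,7aR)-4,4,7a-trimethyl-2-oxo-2,4,5,6,7,7a-hexahydro-1-benzofuran-6-yl hexadecanoate | CCCCCCCCCCCCCCCC(=O)O[C@H]1CC(C)(C)C2=CC(=O)O[C@]2(C)C1 | target

**Step count and risks**

Total step count: 10. Longest linear sequence: 10 steps (from 1 to 16; 3 and 15 are bought and enter directly).

Steps most likely to fail:

1. Step 6 (proposed new method). The catalyst may discriminate poorly between the two enone arms. An uncatalysed or acid-promoted ring closure, possibly beginning during the ester cleavage of step 5, may outrun the chiral ion pair. The enantiomeric purity may also erode through retro-addition before the dehydration. The fallback sets out from 8 and returns to the route at 9. The acid 8 is cyclised with a catalytic amount of DABCO in CH2Cl2 at rt, the known base-mediated intramolecular oxa-Michael lactonisation of quinol acetic acids, to the racemic cis-fused hydroxy lactone F1. F1 is resolved by preparative HPLC on a polysaccharide chiral stationary phase with a neutral eluent. The (3aR,7aR) enantiomer is 9 and goes on to step 7. The (3aS,7aS)-3a-hydroxy-4,7a-dimethyl-3,3a,7,7a-tetrahydro-1-benzofuran-2,6-dione F2 is re-equilibrated with DABCO through the achiral acid 8 to F1 and resubmitted.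

2. Step 8. The methyl group may be delivered to the wrong terminus of the conjugated dienedione (C3 instead of C4). The electron-poor π-system may instead be reduced by electron transfer from the cuprate, or addition at the hindered C4 may be too slow. The fallback sets out from 9 and returns at 13, with the methyl addition moved in front of the dehydration so that the cuprate meets a plain β-methylcyclohexenone. Compound 9 is silylated with 1-(trimethylsilyl)imidazole to the 3a-O-trimethylsilyl ether F3. Me2CuLi/TMSCl at −78 °C should then give the bis-silylated conjugate adduct F4 (not isolated). Aqueous citric acid in methanol removes both silyl groups to give the hydroxy ketone (3aR,7aR)-3a-hydroxy-4,4,7a-trimethylhexahydro-1-benzofuran-2,6-dione F5. Dehydration of this hindered tertiary β-hydroxy lactone with SOCl2/pyridine at 0 °C, through the chlorosulfite F6 (not isolated), gives 13.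

3. Step 4. Water may attack the oxidised ring at an ortho carbon, followed by over-oxidation. Alternatively the activated benzylic CH2 may lose a proton to give a quinone methide, either of which would lower the return of quinol. The fallback sets out from 6 and returns at 7 by a singlet-oxygen route instead of hypervalent iodine. KHSO5 (as the triple salt 2KHSO5·KHSO4·K2SO4) with NaHCO3 in aqueous MeCN generates singlet oxygen, which converts para-alkylphenols into para-hydroperoxy dienones, here tert-butyl (1-hydroperoxy-2,6-dimethyl-4-oxocyclohexa-2,5-dien-1-yl)acetate F7. Reduction of the O–O bond with dimethyl sulfide gives 7.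

**Further compounds**

F1 | step 6 | racemic cis-fused (3aR*,7aR*)-3a-hydroxy-4,7a-dimethyl-3,3a,7,7a-tetrahydro-1-benzofuran-2,6-dione | O=C1C[C@@]2(O)C(C)=CC(=O)C[C@@]2(C)O1.O=C1C[C@]2(O)C(C)=CC(=O)C[C@]2(C)O1
F2 | step 6 | (3aS,7aS)-3a-hydroxy-4,7a-dimethyl-3,3a,7,7a-tetrahydro-1-benzofuran-2,6-dione | O=C1C[C@]2(O)C(C)=CC(=O)C[C@]2(C)O1
F3 | step 8 | (3aR,7aR)-4,7a-dimethyl-3a-(trimethylsilyloxy)-3,3a,7,7a-tetrahydro-1-benzofuran-2,6-dione | O=C1C[C@@]2(O[Si](C)(C)C)C(C)=CC(=O)C[C@@]2(C)O1
F4 | step 8 | (3aR,7aR)-4,4,7a-trimethyl-3a,6-bis(trimethylsilyloxy)-3a,4,7,7a-tetrahydro-1-benzofuran-2(3H)-one | O=C1C[C@@]2(O[Si](C)(C)C)C(C)(C)C=C(O[Si](C)(C)C)C[C@@]2(C)O1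
F5 | step 8 | (3aR,7aR)-3a-hydroxy-4,4,7a-trimethylhexahydro-1-benzofuran-2,6-dione | O=C1C[C@@]2(O)C(C)(C)CC(=O)C[C@@]2(C)O1
F6 | step 8 | 3a-O-chlorosulfite of F5 | O=C1C[C@@]2(OS(=O)Cl)C(C)(C)CC(=O)C[C@@]2(C)O1
F7 | step 4 | tert-butyl (1-hydroperoxy-2,6-dimethyl-4-oxocyclohexa-2,5-dien-1-yl)acetate | CC1=CC(=O)C=C(C)C1(OO)CC(=O)OC(C)(C)C
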